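## Retrosynthetic overview

1. Target 18 ⇐ 17: the two peri-phenols are unmasked last (O–CH3 cleavage).
2. 17 ⇐ 15: the quinone ring, the only ring made and made last, is closed by light, joining the formyl carbon to the distal alkyne carbon (C1–C2 of the quinone).
3. 15 ⇐ 14 + CO + 9: carbonylative Sonogashira coupling; the benzene ring is bought with 10.
4. 9 ⇐ 7 + 8; 7 ⇐ 4 (lactone C=O becomes C≡CH); 4 ⇐ 1 + 2 (decarboxylative alkenylation).
5. The single stereocentre is C2 of (S)-malic acid, bought in 1; none of its four bonds is broken on the way to 18.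

Assumption: 1 (the acetonide of natural (S)-malic acid), 2, 8 and 10 are bought; the target is the (S) (alkannin-series) tiglate, handled as the naphthazarin tautomer drawn in the SMILES.

## Route

Step 1
Reactants: 1 (S)-2-(2,2-dimethyl-5-oxo-1,3-dioxolan-4-yl)acetic acid; 2 (2-methylprop-1-en-1-yl)magnesium bromide
Product: 4 (S)-2,2-dimethyl-5-(3-methylbut-2-en-1-yl)-1,3-dioxolan-4-one, via NHPI ester 3 (not isolated)
Conditions: NHPI, DIC, DMAP (cat.), CH2Cl2, rt; then Ni(acac)2 (10 mol%), 2,2'-bipyridine (10 mol%), (2-methylprop-1-enyl)ZnCl [from 2 + ZnCl2], THF/DMF, rt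
Reagents that add atoms: none
Why: Ni-catalysed decarboxylative alkenylation of the in-situ redox-active ester with an alkenylzinc (radical Negishi-type cross-coupling) works for primary acids; the radical sits on the CH2 next to the stereocentre, whose C–H and C–O bonds are not involved, so the (S) centre bought with 1 is kept.

Step 2
Reactants: 4 (S)-2,2-dimethyl-5-(3-methylbut-2-en-1-yl)-1,3-dioxolan-4-one
Product: 7 (S)-6-methylhept-5-en-1-yn-3-ol, via lactol 5 (not isolated), via hydroxy aldehyde 6 (not isolated)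
Conditions: DIBAL-H (1.2 equiv), CH2Cl2, −78 °C; MeOH; then dimethyl (1-diazo-2-oxopropyl)phosphonate, K2CO3, MeOH, 0 °C → rt
Reagents that add atoms: dimethyl (1-diazo-2-oxopropyl)phosphonate, COP(=O)(OC)C(=[N+]=[N-])C(C)=O
Why: DIBAL stops at the five-membered lactol, which in K2CO3/MeOH opens with loss of acetone to the α-hydroxy aldehyde, and this is homologated by the Ohira–Bestmann variant of the Seyferth–Gilbert reaction (one-pot ester-to-alkyne conversion) faster than it enolises, so the carbinol centre is carried over unchanged.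

Step 3
Reactants: 7 (S)-6-methylhept-5-en-1-yn-3-ol; 8 (E)-2-methylbut-2-enoyl chloride
Product: 9 (S)-6-methylhept-5-en-1-yn-3-yl (E)-2-methylbut-2-enoate
Conditions: 8 (1.3 equiv), Et3N, DMAP (cat.), CH2Cl2, 0 °C → rt
Reagents that add atoms: none
Why: DMAP-catalysed O-acylation of the secondary propargylic alcohol with the acid chloride; the O–C bond at the stereocentre is not broken and the tiglate is the stable (E) isomer.

Step 4
Reactants: 10 2,5-dimethoxybenzaldehyde
Product: 14 2-iodo-3,6-dimethoxybenzaldehyde, via amino alkoxide 11 (not isolated), via aryllithium 12 (not isolated), via iodo amino alkoxide 13 (not isolated)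
Conditions: LiN(Me)CH2CH2NMe2 [amine + n-BuLi], THF, −20 °C; n-BuLi, −20 °C; I2, −78 °C → rt; H2O
Reagents that add atoms: iodine, II
Why: Comins-type in-situ protection and directed ortho-metalation: the α-amino alkoxide and the 5-OMe group together direct lithiation to C6, iodine traps the aryllithium, and water releases the aldehyde.

Step 5
Reactants: 14 2-iodo-3,6-dimethoxybenzaldehyde; 9 (S)-6-methylhept-5-en-1-yn-3-yl (E)-2-methylbut-2-enoate
Product: 15 (S)-1-(2-formyl-3,6-dimethoxyphenyl)-7-methyl-1-oxooct-6-en-2-yn-4-yl (E)-2-methylbut-2-enoate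
Conditions: CO (1 atm), PdCl2(PPh3)2 (5 mol%), Et3N, THF, rt, copper-free, dark
Reagents that add atoms: carbon monoxide, [C-]#[O+]
Why: Carbonylative Sonogashira coupling: oxidative addition, CO insertion into the hindered electron-rich aryl–Pd bond and alkynylation give the ynone under neutral room-temperature conditions that leave the propargylic ester and the stereocentre untouched.

Step 6
Reactants: 15 (S)-1-(2-formyl-3,6-dimethoxyphenyl)-7-methyl-1-oxooct-6-en-2-yn-4-yl (E)-2-methylbut-2-enoate
Product: 17 (S)-1-(5,8-dimethoxy-1,4-dioxo-1,4-dihydronaphthalen-2-yl)-4-methylpent-3-en-1-yl (E)-2-methylbut-2-enoate, via ketene enol 16 (not isolated)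
Conditions: hν (365 nm LED, FEP flow coil, ca. 15 min residence), degassed PhCF3, 5 mM, 25 °C; stop at full conversion of 15, keep product from light
Reagents that add atoms: none
Why: Proposed new method: photoenolisation-triggered Moore-type benzannulation of an o-formylaryl ynone, in which the n,π*-excited ynone carbonyl abstracts the formyl hydrogen through a six-membered transition state (as in the photoenolisation of o-acylbenzaldehydes), the acyl/hydroxypropargyl biradical collapses to the hydroxy-o-quinodimethane ketene 16, the rotamer of 16 with the alkyne on the ketene side closes ketene carbon to distal alkyne carbon with rearomatisation, and an O-to-C hydrogen shift gives the quinone; the closest known reactions are the photoisomerisation of o-acylbenzaldehydes to phthalides through such ketene enols and the thermal Moore ring expansion of 4-alkynyl-4-hydroxycyclobutenones to quinones through the same kind of ene-yne-ketene; the step is a reagent-free isomerisation and the stereocentre lies outside the reacting array.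

Step 7
Reactants: 17 (S)-1-(5,8-dimethoxy-1,4-dioxo-1,4-dihydronaphthalen-2-yl)-4-methylpent-3-en-1-yl (E)-2-methylbut-2-enoate
Product: 18 (S)-1-(5,8-dihydroxy-1,4-dioxo-1,4-dihydronaphthalen-2-yl)-4-methylpent-3-en-1-yl (E)-2-methylbut-2-enoate
Conditions: BCl3 (4 equiv), CH2Cl2, −78 → −20 °C; aq. NaHCO3
Reagents that add atoms: none
Why: Chelation-assisted Lewis-acid ether cleavage: BCl3 binds each peri-methoxy/quinone-carbonyl pair and chloride removes the methyl groups at low temperature, where the ester, the trisubstituted alkene and the stereocentre (ionisation next to the electron-poor quinone is disfavoured) should survive.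

## Compound list

1 | (S)-2-(2,2-dimethyl-5-oxo-1,3-dioxolan-4-yl)acetic acid | OC(=O)C[C@@H]1OC(C)(C)OC1=O | starting material
2 | (2-methylprop-1-en-1-yl)magnesium bromide | CC(C)=C[Mg]Br | starting material
3 | 1,3-dioxoisoindolin-2-yl (S)-2-(2,2-dimethyl-5-oxo-1,3-dioxolan-4-yl)acetate (NHPI ester) | O=C(C[C@@H]1OC(C)(C)OC1=O)ON1C(=O)c2ccccc2C1=O | intermediate (not isolated)
4 | (S)-2,2-dimethyl-5-(3-methylbut-2-en-1-yl)-1,3-dioxolan-4-one | CC(C)=CC[C@@H]1OC(C)(C)OC1=O | intermediate
5 | (5S)-2,2-dimethyl-5-(3-methylbut-2-en-1-yl)-1,3-dioxolan-4-ol (lactol, both anomers) | CC(C)=CC[C@@H]1OC(C)(C)OC1O | intermediate (not isolated)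
6 | (S)-2-hydroxy-5-methylhex-4-enal | CC(C)=CC[C@H](O)C=O | intermediate (not isolated)
7 | (S)-6-methylhept-5-en-1-yn-3-ol | CC(C)=CC[C@H](O)C#C | intermediate
8 | (E)-2-methylbut-2-enoyl chloride (tigloyl chloride) | C/C=C(\C)C(Cl)=O | starting material
9 | (S)-6-methylhept-5-en-1-yn-3-yl (E)-2-methylbut-2-enoate | C/C=C(\C)C(=O)O[C@@H](CC=C(C)C)C#C | intermediate
10 | 2,5-dimethoxybenzaldehyde | COc1ccc(OC)c(C=O)c1 | starting material
11 | lithium (2,5-dimethoxyphenyl){[2-(dimethylamino)ethyl](methyl)amino}methanolate (racemic at the aminal carbon) | [Li]OC(N(C)CCN(C)C)c1cc(OC)ccc1OC | intermediate (not isolated)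
12 | 6-lithio derivative of 11 (lithium ortho to the aminal carbon and to the 5-OMe group) | [Li]OC(N(C)CCN(C)C)c1c([Li])c(OC)ccc1OC | intermediate (not isolated)
13 | lithium (2-iodo-3,6-dimethoxyphenyl){[2-(dimethylamino)ethyl](methyl)amino}methanolate | [Li]OC(N(C)CCN(C)C)c1c(I)c(OC)ccc1OC | intermediate (not isolated)
14 | 2-iodo-3,6-dimethoxybenzaldehyde | O=Cc1c(I)c(OC)ccc1OC | intermediate
15 | (S)-1-(2-formyl-3,6-dimethoxyphenyl)-7-methyl-1-oxooct-6-en-2-yn-4-yl (E)-2-methylbut-2-enoate | C/C=C(\C)C(=O)O[C@@H](CC=C(C)C)C#CC(=O)c1c(OC)ccc(OC)c1C=O | intermediate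
16 | (S,Z)-1-hydroxy-1-[2,5-dimethoxy-6-(oxomethylidene)cyclohexa-2,4-dien-1-ylidene]-7-methyloct-6-en-2-yn-4-yl (E)-2-methylbut-2-enoate (ketene enol, alkynyl group on the ketene side) | C/C=C(\C)C(=O)O[C@@H](CC=C(C)C)C#C/C(O)=C1/C(OC)=CC=C(OC)C1=C=O | intermediate (not isolated)
17 | (S)-1-(5,8-dimethoxy-1,4-dioxo-1,4-dihydronaphthalen-2-yl)-4-methylpent-3-en-1-yl (E)-2-methylbut-2-enoate | C/C=C(\C)C(=O)O[C@@H](CC=C(C)C)C1=CC(=O)c2c(OC)ccc(OC)c2C1=O | intermediate
18 | (S)-1-(5,8-dihydroxy-1,4-dioxo-1,4-dihydronaphthalen-2-yl)-4-methylpent-3-en-1-yl (E)-2-methylbut-2-enoate | C/C=C(\C)C(=O)O[C@@H](CC=C(C)C)C1=CC(=O)c2c(O)ccc(O)c2C1=O | target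

## Step count and risks

Total: 7 steps. Longest linear sequence: 6 steps (1 → 4 → 7 → 9 → 15 → 17 → 18); the arene branch 10 → 14 adds one step.

**Step 6 (the proposed new step) is the most likely to fail.** The known fate of ketene enols from o-acylbenzaldehydes is lactonisation, so the rotamer of 16 with OH on the ketene side may give the 3-alkynylphthalide instead. Five-ring closure to an alkylidene-indanedione is a second possible leak. If the ring-closed intermediate has σ-radical character at C3, it could add to the prenyl double bond (5-exo). The quinone 17 is itself light-sensitive. The fallback uses known chemistry, sets out from alkyne ester 9 (14 and 15 are then not needed) and comes back at 17. Bought 2-bromo-1,4-dimethoxybenzene is converted (n-BuLi; Cr(CO)6; Me3OBF4) into the Fischer carbene complex pentacarbonyl[(2,5-dimethoxyphenyl)(methoxy)methylidene]chromium F1. Heating F1 with 9 in THF at 50 °C (Dötz benzannulation, the larger alkyne substituent ending next to the new phenol) gives the naphthol (S)-1-(1-hydroxy-4,5,8-trimethoxynaphthalen-2-yl)-4-methylpent-3-en-1-yl (E)-2-methylbut-2-enoate F2. Crude F2 is oxidised with CAN in aqueous MeCN at 0 °C to 17.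

**Step 7 is the second risk.** The second peri-demethylation may be sluggish, and HCl/BCl3 may attack the prenyl double bond. The fallback sets out from 17 and comes back at 18, and is oxidative instead of Lewis-acidic. AgO with 6 M HNO3 in dioxane at rt converts the dimethoxy ring into the bis-quinone (S)-4-methyl-1-(1,4,5,8-tetraoxo-1,4,5,8-tetrahydronaphthalen-2-yl)pent-3-en-1-yl (E)-2-methylbut-2-enoate F3. F3 is reduced in the work-up (aq. Na2S2O4, then air) to 18.

**Step 2 is the third risk.** The free α-hydroxy aldehyde 6 may partly racemise or oligomerise in K2CO3/MeOH before homologation, and 7 is volatile. The fallback sets out from 4 and comes back at 7, and uses an open-chain, O-silylated aldehyde. Acidic methanolysis of 4 (MeOH, cat. HCl) gives methyl (S)-2-hydroxy-5-methylhex-4-enoate F4. TBSCl/imidazole gives methyl (S)-2-[(tert-butyldimethylsilyl)oxy]-5-methylhex-4-enoate F5. DIBAL-H in toluene at −78 °C gives (S)-2-[(tert-butyldimethylsilyl)oxy]-5-methylhex-4-enal F6. The Ohira–Bestmann reaction gives (S)-tert-butyldimethyl[(6-methylhept-5-en-1-yn-3-yl)oxy]silane F7, and TBAF in THF returns 7.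

Further compounds
F1 | step 6 | pentacarbonyl[(2,5-dimethoxyphenyl)(methoxy)methylidene]chromium | COC(c1cc(OC)ccc1OC)=[Cr](=C=O)(=C=O)(=C=O)(=C=O)=C=O
F2 | step 6 | (S)-1-(1-hydroxy-4,5,8-trimethoxynaphthalen-2-yl)-4-methylpent-3-en-1-yl (E)-2-methylbut-2-enoate | C/C=C(\C)C(=O)O[C@@H](CC=C(C)C)c1cc(OC)c2c(OC)ccc(OC)c2c1O
F3 | step 7 | (S)-4-methyl-1-(1,4,5,8-tetraoxo-1,4,5,8-tetrahydronaphthalen-2-yl)pent-3-en-1-yl (E)-2-methylbut-2-enoate | C/C=C(\C)C(=O)O[C@@H](CC=C(C)C)C1=CC(=O)C2=C(C1=O)C(=O)C=CC2=O
F4 | step 2 | methyl (S)-2-hydroxy-5-methylhex-4-enoate | COC(=O)[C@@H](O)CC=C(C)C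
F5 | step 2 | methyl (S)-2-[(tert-butyldimethylsilyl)oxy]-5-methylhex-4-enoate | COC(=O)[C@@H](O[Si](C)(C)C(C)(C)C)CC=C(C)C
F6 | step 2 | (S)-2-[(tert-butyldimethylsilyl)oxy]-5-methylhex-4-enal | O=C[C@@H](O[Si](C)(C)C(C)(C)C)CC=C(C)C
F7 | step 2 | (S)-tert-butyldimethyl[(6-methylhept-5-en-1-yn-3-yl)oxy]silane | C#C[C@@H](O[Si](C)(C)C(C)(C)C)CC=C(C)C
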